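**Plan**
Retrosynthesis: the two angelates are removed; the cyclobutane bond C4–C5 of the enone ring is cut by reversing a 1,2-shift (C5 back from C4 to C3), which turns ring C1–C2–C3–C4–C5–C11 into the cyclopentene ring C1–C2–C3–C5–C11 of a bicyclo[2.2.1]heptene carrying an amine on C4. Then C3–C4 and C10–C11 are cut (formal Diels–Alder), followed by the C4–N, C9–C10, C7–C8 and C5–C6 bonds.
Forward: (R)-4-silyloxycyclopentenone gets C6 by a Mukaiyama–Michael reaction; the chain C7–C10 is built by alkoxyallylboration, Nozaki–Hiyama–Kishi coupling and nitration. The seven-membered ring and the norbornene form together in a silyloxydiene/nitroalkene cycloaddition; the cyclobutane and the cyclohexenone form together in the deaminative shift.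
Enabling feature: C4 sits between bridgehead C3, whose positive charge is absorbed by the C1–C2 silyl enol ether (the future enone), and the one-carbon bridge C5, which is anti-periplanar to an endo leaving group on C4.
Stereochemistry: C5 comes from the commercial (R)-silyloxy enone; C7/C8 from the chiral allylborane (syn); C9 from Felkin–Anh addition; C10, C11 and C4 from the tether (exo chain) and the E-nitroalkene (endo nitrogen); C4 is inverted and C5 retained in the shift.

Key step: step 12

Remark: atom numbers C1–C11 in names and comments follow the longipinane numbering of the target (C1 ketone, C2=C3 alkene, C4 and C11 bridgeheads, C5 and C10 the other cyclobutane carbons, C6 the gem-dimethyl carbon, C7–C9 the oxygenated carbons).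

Step 1
Reactants: 1 (R)-4-(tert-butyldimethylsilyloxy)cyclopent-2-en-1-one
Product: 3 (R)-2-methyl-2-(4-oxocyclopent-2-en-1-yl)propanal, via silyloxy ketone 2 (not isolated)
Conditions: 2-methyl-1-(trimethylsilyloxy)prop-1-ene, TiCl4, CH2Cl2, −78 °C; aqueous NaHCO3; then DBU, CH2Cl2, 0 °C
Reagents that add atoms: 2-methyl-1-(trimethylsilyloxy)prop-1-ene CC(C)=CO[Si](C)(C)C
Why: Mukaiyama–Michael addition of the aldehyde silyl enol ether should occur at the β-carbon anti to the silyloxy group, and E1cB loss of silanol should then give the 4-substituted enone, which fixes C5 and creates the quaternary C6.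

Step 2
Reactants: 3 (R)-2-methyl-2-(4-oxocyclopent-2-en-1-yl)propanal
Product: 4 (4R)-4-[(3S,4S)-3-hydroxy-4-(methoxymethoxy)-2-methylhex-5-en-2-yl]cyclopent-2-en-1-one
Conditions: allyl methoxymethyl ether, s-BuLi, THF, −78 °C; (+)-B-methoxydiisopinocampheylborane; BF3·OEt2; then 3, −78 °C; ethanolamine work-up
Reagents that add atoms: allyl methoxymethyl ether C=CCOCOC
Why: Brown alkoxyallylboration through a chair transition state should add the (Z)-γ-alkoxyallyl group to the Re face of the aldehyde (reagent control) and give the 7,8-syn diol monoether, while the less electrophilic enone ketone is left alone.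

Step 3
Reactants: 4 (4R)-4-[(3S,4S)-3-hydroxy-4-(methoxymethoxy)-2-methylhex-5-en-2-yl]cyclopent-2-en-1-one
Product: 5 (4R)-4-[(3S,4S)-3,4-bis(methoxymethoxy)-2-methylhex-5-en-2-yl]cyclopent-2-en-1-one
Conditions: MOMCl, iPr2NEt, Bu4NI (cat.), CH2Cl2, 40 °C
Reagents that add atoms: chloromethyl methyl ether COCCl
Why: O-alkylation with the chloromethyl ether (acetal protection) should cap the hindered C7 hydroxyl so that O7 and O8 carry the same group and can be freed together later.

Step 4
Reactants: 5 (4R)-4-[(3S,4S)-3,4-bis(methoxymethoxy)-2-methylhex-5-en-2-yl]cyclopent-2-en-1-one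
Product: 6 {[(3S,4R)-4-[(3S,4S)-3,4-bis(methoxymethoxy)-2-methylhex-5-en-2-yl]-3-methylcyclopent-1-en-1-yl]oxy}trimethylsilane
Conditions: Me2CuLi (from CuI and MeLi), TMSCl, THF, −78 °C; Et3N, then aqueous NaHCO3
Reagents that add atoms: lithium dimethylcuprate [Li+].C[Cu-]C; chlorotrimethylsilane C[Si](C)(C)Cl
Why: Conjugate addition of the Gilman cuprate should deliver the future C3 methyl trans to the bulky C5 substituent, and TMSCl should trap the enolate regiospecifically (the new C3 stereocenter is removed in the next step).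

Step 5
Reactants: 6 {[(3S,4R)-4-[(3S,4S)-3,4-bis(methoxymethoxy)-2-methylhex-5-en-2-yl]-3-methylcyclopent-1-en-1-yl]oxy}trimethylsilane
Product: 7 (4R)-4-[(3S,4S)-3,4-bis(methoxymethoxy)-2-methylhex-5-en-2-yl]-3-methylcyclopent-2-en-1-one
Conditions: Pd(OAc)2 (1.1 equiv), MeCN, 25 °C
Reagents that add atoms: none
Why: Saegusa–Ito oxidation (palladium enolate, β-hydride elimination from C3) should restore the enone with the methyl group on the β-carbon next to the C5 stereocenter, which is no longer α to the carbonyl and so cannot epimerise.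

Step 6
Reactants: 7 (4R)-4-[(3S,4S)-3,4-bis(methoxymethoxy)-2-methylhex-5-en-2-yl]-3-methylcyclopent-2-en-1-one
Product: 8 (2R,3S)-2,3-bis(methoxymethoxy)-4-methyl-4-[(1R)-2-methyl-4-oxocyclopent-2-en-1-yl]pentanal
Conditions: O3, CH2Cl2/MeOH, −78 °C (Sudan red end point); then PPh3
Reagents that add atoms: ozone [O-][O+]=O
Why: Ozonolysis should cleave the electron-rich terminal vinyl group much faster than the electron-poor enone double bond and give the α-alkoxy aldehyde (C9).

Step 7
Reactants: 8 (2R,3S)-2,3-bis(methoxymethoxy)-4-methyl-4-[(1R)-2-methyl-4-oxocyclopent-2-en-1-yl]pentanal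
Product: 9 (4R)-4-[(3S,4S,5S)-5-hydroxy-3,4-bis(methoxymethoxy)-2,6-dimethylhept-6-en-2-yl]-3-methylcyclopent-2-en-1-one
Conditions: 2-bromopropene, CrCl2 (4 equiv), NiCl2 (cat.), DMF, 25 °C
Reagents that add atoms: 2-bromopropene CC(Br)=C
Why: The Nozaki–Hiyama–Kishi reaction is aldehyde-selective in the presence of the enone, and Felkin–Anh addition to the α-alkoxy aldehyde should give the 8,9-anti carbinol (9S).

Step 8
Reactants: 9 (4R)-4-[(3S,4S,5S)-5-hydroxy-3,4-bis(methoxymethoxy)-2,6-dimethylhept-6-en-2-yl]-3-methylcyclopent-2-en-1-one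
Product: 10 (4R)-4-[(3S,4R,5S)-5-(tert-butyldimethylsilyloxy)-3,4-bis(methoxymethoxy)-2,6-dimethylhept-6-en-2-yl]-3-methylcyclopent-2-en-1-one
Conditions: TBSOTf, 2,6-lutidine, CH2Cl2, −78 to 0 °C
Reagents that add atoms: tert-butyldimethylsilyl triflate CC(C)(C)[Si](C)(C)OS(=O)(=O)C(F)(F)F
Why: Silylation with the silyl triflate should protect the hindered C9 hydroxyl with a group that survives to the end and keeps O9 distinct from O7 and O8.

Step 9
Reactants: 10 (4R)-4-[(3S,4R,5S)-5-(tert-butyldimethylsilyloxy)-3,4-bis(methoxymethoxy)-2,6-dimethylhept-6-en-2-yl]-3-methylcyclopent-2-en-1-one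
Product: 11 (4R)-4-[(3S,4R,5S,6E)-5-(tert-butyldimethylsilyloxy)-3,4-bis(methoxymethoxy)-2,6-dimethyl-7-nitrohept-6-en-2-yl]-3-methylcyclopent-2-en-1-one
Conditions: AgNO2, TEMPO, 4 Å molecular sieves, 1,2-dichloroethane, 70 °C
Reagents that add atoms: silver nitrite [Ag+].[O-]N=O
Why: Radical nitration–dehydrogenation (NO2 radical adds to the terminal carbon, TEMPO removes the hydrogen next to nitrogen) should convert the 1,1-disubstituted alkene into the E-nitroalkene, the electron-poor enone being inert.

Step 10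
Reactants: 11 (4R)-4-[(3S,4R,5S,6E)-5-(tert-butyldimethylsilyloxy)-3,4-bis(methoxymethoxy)-2,6-dimethyl-7-nitrohept-6-en-2-yl]-3-methylcyclopent-2-en-1-one
Product: 13 nitro cycloadduct (2-triisopropylsilyloxybicyclo[2.2.1]hept-2-ene core: bridgeheads C11–H and C3–Me; C5 as one-carbon bridge with H syn to the enol ether; C10 with endo methyl; endo nitro on C4; chain C6–C9 spanning C5 and exo-C10), via silyloxydiene 12 (not isolated)
Conditions: TIPSOTf (1.5 equiv), iPr2NEt, CH2Cl2, −78 to 0 °C
Reagents that add atoms: triisopropylsilyl triflate CC(C)[Si](C(C)C)(C(C)C)OS(=O)(=O)C(F)(F)F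
Why: Soft enolisation at the unhindered α′-CH2 (C11) should give the 2-silyloxycyclopentadiene, which should undergo an intramolecular Diels–Alder reaction (or stepwise double Michael addition) with the nitroalkene below 0 °C, before any [1,5]-hydrogen shift; the nucleophilic terminus C11 bonds to C10, C3 bonds to the nitro carbon C4, the tether forces the chain onto the diene face bearing C6 and into the exo position, and the E-alkene places nitrogen endo.

Step 11
Reactants: 13 nitro cycloadduct
Product: 14 endo amine (the C4 nitro group of 13 replaced by NH2)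
Conditions: LiAlH4, Et2O, 0 to 25 °C; Fieser work-up
Reagents that add atoms: none
Why: Hydride reduction of the secondary nitro group should give the primary amine with retention at C4, while the silyl enol ether and the silyl and acetal ethers are stable to the basic reagent.

Step 12
Reactants: 14 endo amine
Product: 16 (4R,5S,7S,8R,9S,10R,11R)-9-(tert-butyldimethylsilyloxy)-7,8-bis(methoxymethoxy)longipin-2-en-1-one, via diazonium acetate 15 (not isolated)
Conditions: NaNO2, AcOH/THF/H2O, 0 °C
Reagents that add atoms: none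
Why: Proposed new method: diazotisation of the endo amine gives the diazonium ion, and as N2 leaves the anti-periplanar C3–C5 bond migrates from C3 to C4, while the charge arriving at C3 is taken up by the adjacent C1–C2 silyl enol ether as a silyloxyallyl cation that loses the silyl group to give the C1 ketone and the C2=C3 double bond. The closest known reaction types are the Tiffeneau–Demjanov and semipinacol deaminations (here vinylogous, the oxygen donor being an enol ether) and the bornyl–pinyl Wagner–Meerwein shift. The six-membered ring C1–C2–C3–C4–C5–C11 arises by ring expansion of the cyclopentene C1–C2–C3–C5–C11 (C4 inserted between C3 and C5), and the cyclobutane C4–C5–C11–C10 by the matching contraction of the cyclopentane C3–C4–C10–C11–C5, both through the same 1,2-shift. C4 is set by inversion of the endo C–N bond and C5 migrates with retention; C10 and C11 are untouched. The step needs migration of C5 in preference to acetate capture, π-participation of the enol ether or a hydride shift; this is secured by the endo leaving group (only the C3–C5 bond is anti-periplanar), by the fully substituted C3 and C10 (no hydride to shift), and by the enol ether push that makes the shift a semipinacol-type process despite the gain in ring strain.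

Step 13
Reactants: 16 (4R,5S,7S,8R,9S,10R,11R)-9-(tert-butyldimethylsilyloxy)-7,8-bis(methoxymethoxy)longipin-2-en-1-one
Product: 17 (4R,5S,7S,8R,9S,10R,11R)-9-(tert-butyldimethylsilyloxy)-7,8-dihydroxylongipin-2-en-1-one
Conditions: ZnBr2, n-PrSH, CH2Cl2, 0 °C
Reagents that add atoms: none
Why: Lewis acid activation of the acetals with thiol capture of the methoxymethyl cation should remove both methoxymethyl groups while the hindered silyl ether at O9 and the enone remain.

Step 14
Reactants: 17 (4R,5S,7S,8R,9S,10R,11R)-9-(tert-butyldimethylsilyloxy)-7,8-dihydroxylongipin-2-en-1-one; 18 angelic acid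
Product: 19 (4R,5S,7S,8R,9S,10R,11R)-7,8-bis(angeloyloxy)-9-(tert-butyldimethylsilyloxy)longipin-2-en-1-one
Conditions: 18 (4 equiv), 2,4,6-trichlorobenzoyl chloride (4 equiv), Et3N, toluene, 25 °C; then 17, toluene, 80 °C
Reagents that add atoms: angelic acid (second molecule) C/C=C(/C)C(=O)O
Why: Yamaguchi-type acylation through the mixed anhydride, run with an excess of the activated acid so that two molecules of angelic acid are taken up per molecule of 17 and without a nucleophilic catalyst, should esterify both secondary hydroxyls (O7 and O8) in the same operation without Z-to-E isomerisation of the angeloyl groups.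

Step 15
Reactants: 19 (4R,5S,7S,8R,9S,10R,11R)-7,8-bis(angeloyloxy)-9-(tert-butyldimethylsilyloxy)longipin-2-en-1-one
Product: 20 rastevione, (4R,5S,7S,8S,9S,10R,11R)-7,8-bis(angeloyloxy)-9-hydroxylongipin-2-en-1-one
Conditions: HF·pyridine, THF/pyridine, 0 to 25 °C
Reagents that add atoms: none
Why: Fluoride-mediated desilylation under buffered, mildly acidic conditions should free the C9 hydroxyl without acyl migration or isomerisation of the angelates.

**Compound list**
1 | (R)-4-(tert-butyldimethylsilyloxy)cyclopent-2-en-1-one | O=C1C=C[C@H](O[Si](C)(C)C(C)(C)C)C1 | starting material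
2 | 2-[(1S,2R)-2-(tert-butyldimethylsilyloxy)-4-oxocyclopentyl]-2-methylpropanal (trans Michael adduct) | O=CC(C)(C)[C@@H]1CC(=O)C[C@H]1O[Si](C)(C)C(C)(C)C | intermediate
3 | (R)-2-methyl-2-(4-oxocyclopent-2-en-1-yl)propanal | O=CC(C)(C)[C@H]1C=CC(=O)C1 | intermediate
4 | (4R)-4-[(3S,4S)-3-hydroxy-4-(methoxymethoxy)-2-methylhex-5-en-2-yl]cyclopent-2-en-1-one | C=C[C@H](OCOC)[C@@H](O)C(C)(C)[C@H]1C=CC(=O)C1 | intermediate
5 | (4R)-4-[(3S,4S)-3,4-bis(methoxymethoxy)-2-methylhex-5-en-2-yl]cyclopent-2-en-1-one | C=C[C@H](OCOC)[C@@H](OCOC)C(C)(C)[C@H]1C=CC(=O)C1 | intermediate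
6 | {[(3S,4R)-4-[(3S,4S)-3,4-bis(methoxymethoxy)-2-methylhex-5-en-2-yl]-3-methylcyclopent-1-en-1-yl]oxy}trimethylsilane | C=C[C@H](OCOC)[C@@H](OCOC)C(C)(C)[C@@H]1CC(O[Si](C)(C)C)=C[C@H]1C | intermediate
7 | (4R)-4-[(3S,4S)-3,4-bis(methoxymethoxy)-2-methylhex-5-en-2-yl]-3-methylcyclopent-2-en-1-one | C=C[C@H](OCOC)[C@@H](OCOC)C(C)(C)[C@@H]1CC(=O)C=C1C | intermediate
8 | (2R,3S)-2,3-bis(methoxymethoxy)-4-methyl-4-[(1R)-2-methyl-4-oxocyclopent-2-en-1-yl]pentanal | O=C[C@H](OCOC)[C@@H](OCOC)C(C)(C)[C@@H]1CC(=O)C=C1C | intermediate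
9 | (4R)-4-[(3S,4S,5S)-5-hydroxy-3,4-bis(methoxymethoxy)-2,6-dimethylhept-6-en-2-yl]-3-methylcyclopent-2-en-1-one | C=C(C)[C@H](O)[C@H](OCOC)[C@@H](OCOC)C(C)(C)[C@@H]1CC(=O)C=C1C | intermediate
10 | (4R)-4-[(3S,4R,5S)-5-(tert-butyldimethylsilyloxy)-3,4-bis(methoxymethoxy)-2,6-dimethylhept-6-en-2-yl]-3-methylcyclopent-2-en-1-one | C=C(C)[C@H](O[Si](C)(C)C(C)(C)C)[C@H](OCOC)[C@@H](OCOC)C(C)(C)[C@@H]1CC(=O)C=C1C | intermediate
11 | (4R)-4-[(3S,4R,5S,6E)-5-(tert-butyldimethylsilyloxy)-3,4-bis(methoxymethoxy)-2,6-dimethyl-7-nitrohept-6-en-2-yl]-3-methylcyclopent-2-en-1-one | [O-][N+](=O)/C=C(\C)[C@H](O[Si](C)(C)C(C)(C)C)[C@H](OCOC)[C@@H](OCOC)C(C)(C)[C@@H]1CC(=O)C=C1C | intermediate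
12 | 2-(triisopropylsilyloxy)cyclopenta-1,3-diene from 11 (diene C11=C1(OSi)–C2=C3(Me); sp3 C5 keeps H and the nitroalkene chain) | [O-][N+](=O)/C=C(\C)[C@H](O[Si](C)(C)C(C)(C)C)[C@H](OCOC)[C@@H](OCOC)C(C)(C)[C@@H]1C=C(O[Si](C(C)C)(C(C)C)C(C)C)C=C1C | intermediate
13 | nitro cycloadduct: 2-(triisopropylsilyloxy)bicyclo[2.2.1]hept-2-ene with bridgeheads C11–H and C3–Me, bridge C5 (H syn to the enol ether), endo-NO2 on C4, endo-Me on C10, and the chain C6(Me2)–C7(OMOM)–C8(OMOM)–C9(OTBS) linking C5 to exo-C10 | CC(C)[Si](C(C)C)(C(C)C)OC1=C[C@]2(C)[C@H]([N+](=O)[O-])[C@]3(C)[C@H]1[C@H]2C(C)(C)[C@H](OCOC)[C@@H](OCOC)[C@H]3O[Si](C)(C)C(C)(C)C | intermediate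
14 | endo amine corresponding to 13 (NH2 on C4) | CC(C)[Si](C(C)C)(C(C)C)OC1=C[C@]2(C)[C@H](N)[C@]3(C)[C@H]1[C@H]2C(C)(C)[C@H](OCOC)[C@@H](OCOC)[C@H]3O[Si](C)(C)C(C)(C)C | intermediate
15 | endo diazonium acetate corresponding to 14 | CC(C)[Si](C(C)C)(C(C)C)OC1=C[C@]2(C)[C@H]([N+]#N)[C@]3(C)[C@H]1[C@H]2C(C)(C)[C@H](OCOC)[C@@H](OCOC)[C@H]3O[Si](C)(C)C(C)(C)C.CC(=O)[O-] | intermediate
16 | (4R,5S,7S,8R,9S,10R,11R)-9-(tert-butyldimethylsilyloxy)-7,8-bis(methoxymethoxy)longipin-2-en-1-one | COCO[C@@H]1[C@@H](OCOC)C(C)(C)[C@@H]2[C@H]3C(=O)C=C(C)[C@@H]2[C@@]3(C)[C@@H]1O[Si](C)(C)C(C)(C)C | intermediate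
17 | (4R,5S,7S,8R,9S,10R,11R)-9-(tert-butyldimethylsilyloxy)-7,8-dihydroxylongipin-2-en-1-one | O[C@@H]1[C@@H](O)C(C)(C)[C@@H]2[C@H]3C(=O)C=C(C)[C@@H]2[C@@]3(C)[C@@H]1O[Si](C)(C)C(C)(C)C | intermediate
18 | angelic acid, (Z)-2-methylbut-2-enoic acid | C/C=C(/C)C(=O)O | starting material
19 | (4R,5S,7S,8R,9S,10R,11R)-7,8-bis(angeloyloxy)-9-(tert-butyldimethylsilyloxy)longipin-2-en-1-one | C/C=C(/C)C(=O)O[C@@H]1[C@@H](OC(=O)/C(C)=C\C)C(C)(C)[C@@H]2[C@H]3C(=O)C=C(C)[C@@H]2[C@@]3(C)[C@@H]1O[Si](C)(C)C(C)(C)C | intermediate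
20 | rastevione, (4R,5S,7S,8S,9S,10R,11R)-7,8-bis(angeloyloxy)-9-hydroxylongipin-2-en-1-one | C/C=C(/C)C(=O)O[C@@H]1[C@@H](OC(=O)/C(C)=C\C)C(C)(C)[C@@H]2[C@H]3C(=O)C=C(C)[C@@H]2[C@@]3(C)[C@@H]1O | target

**Totals and risks**
Total step count: 15. Longest linear sequence: 15 steps (1 to 20).

The three steps most likely to fail:

Step 12 (proposed new method). What may go wrong: hydrolysis of the silyl enol ether before ionisation (leaving an unassisted cation), capture of the cation by acetate or water, or loss of the endo configuration at C4 through a diazoalkane, which would open the way to π-participation of the enol ether. Fallback, by known reaction types: set out from 13 and carry out a Nef reaction (NaOMe, then TiCl3/NH4OAc buffer); the aqueous acid also unmasks the C1 ketone and should give the diketone F1. Soft enolisation (TIPSOTf, Et3N) can touch only the C1 ketone, because the C4 ketone has no α-hydrogen, and should give the enol ether ketone F2. Dissolving-metal reduction (Li, NH3, t-BuOH) should give the thermodynamically preferred endo alcohol F3, as the exo face is blocked by the C6 chain. Mesylation (MsCl, Et3N) should give the endo mesylate F4, and buffered solvolysis (2,6-lutidine, CF3CH2OH) should bring about the same Wagner–Meerwein shift in its classical sulfonate form, rejoining the route at 16.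

Step 10. What may go wrong: [1,5]-hydrogen shift in the cyclopentadiene before cyclisation, deprotonation or isomerisation of the nitroalkene by the amine base, or a sluggish ring closure that must form two quaternary carbons (C3 and C10). Fallback: set out from 11 and use secondary-amine catalysis (pyrrolidine, AcOH, CHCl3, 25 °C); the cross-conjugated 2-aminodiene formed at C11 should add to the nitroalkene in an enamine-mediated double Michael reaction and, after hydrolysis, give the nitro ketone F5. Silylation of F5 (TIPSOTf, Et3N), which can enolise only towards C2, returns to the route at 13.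

Step 9. What may go wrong: hydrogen abstraction from the methyl group or from C9 instead of the nitromethyl carbon (giving allylic nitro isomers), or poor conversion at the hindered alkene. Fallback: set out from 10 and cleave the 1,1-disubstituted alkene selectively by ozonolysis to the methyl ketone F6; a Henry addition of nitromethane (tetramethylguanidine, neat MeNO2) should give the tertiary nitro alcohol F7, and dehydration (MsCl, Et3N, then equilibration) should give the E-nitroalkene, rejoining the route at 11.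

Further compounds
F1 | step 12 | diketone from 13 (C1 and C4 ketones; same bicyclo[2.2.1]heptane core) | O=C1C[C@]2(C)C(=O)[C@]3(C)[C@H]1[C@H]2C(C)(C)[C@H](OCOC)[C@@H](OCOC)[C@H]3O[Si](C)(C)C(C)(C)C
F2 | step 12 | C1 triisopropylsilyl enol ether of F1 with the C4 ketone free | CC(C)[Si](C(C)C)(C(C)C)OC1=C[C@]2(C)C(=O)[C@]3(C)[C@H]1[C@H]2C(C)(C)[C@H](OCOC)[C@@H](OCOC)[C@H]3O[Si](C)(C)C(C)(C)C
F3 | step 12 | endo C4 alcohol from F2 | CC(C)[Si](C(C)C)(C(C)C)OC1=C[C@]2(C)[C@H](O)[C@]3(C)[C@H]1[C@H]2C(C)(C)[C@H](OCOC)[C@@H](OCOC)[C@H]3O[Si](C)(C)C(C)(C)C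
F4 | step 12 | endo C4 mesylate from F3 | CC(C)[Si](C(C)C)(C(C)C)OC1=C[C@]2(C)[C@H](OS(C)(=O)=O)[C@]3(C)[C@H]1[C@H]2C(C)(C)[C@H](OCOC)[C@@H](OCOC)[C@H]3O[Si](C)(C)C(C)(C)C
F5 | step 10 | nitro ketone (C1 ketone; endo-NO2 on C4; same bicyclo[2.2.1]heptane core as 13) | O=C1C[C@]2(C)[C@H]([N+](=O)[O-])[C@]3(C)[C@H]1[C@H]2C(C)(C)[C@H](OCOC)[C@@H](OCOC)[C@H]3O[Si](C)(C)C(C)(C)C
F6 | step 9 | methyl ketone from 10 (C10 ketone) | CC(=O)[C@H](O[Si](C)(C)C(C)(C)C)[C@H](OCOC)[C@@H](OCOC)C(C)(C)[C@@H]1CC(=O)C=C1C
F7 | step 9 | tertiary nitro alcohol from F6 (both C10 epimers) | [O-][N+](=O)CC(C)(O)[C@H](O[Si](C)(C)C(C)(C)C)[C@H](OCOC)[C@@H](OCOC)C(C)(C)[C@@H]1CC(=O)C=C1C
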